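**Strategy.** The ten-membered carbocycle is closed last, between the vinylic carbon C10 (which carries the exocyclic C14 methylene) and the carbonyl carbon C1. A CrCl2/NiCl2-mediated Nozaki–Hiyama–Kishi addition of a C10 alkenyl bromide to a C1 aldehyde forms this bond and the ring in one operation; oxidation then gives the 1-oxo-10(14)-ene. The step exploits the α-methylene ketone C14=C10–C1=O and the turn that the cis-4,5-epoxide and the planar butenolide ring (O–C12–C11=C7–C6) impose on the chain. Its precursor is an acyclic bromo aldehyde that already carries the butenolide, the 13-acetate, the 8-methacrylate and all four stereocentres.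

Key step: step 13

Remark on numbering: germacranolide numbering is used (C1 ketone carbon, C4/C5 epoxide with C15 methyl on C4, C6 lactone carbinol, C7=C11 butenolide alkene, C8 methacrylate carbinol, C10=C14 exocyclic alkene, C12 lactone carbonyl, C13 acetoxymethyl carbon).

Assumption: esters 1 and 2 are taken as catalogue compounds (each is otherwise one protection step from methyl 3-hydroxypropanoate or methyl glycolate); B-bromodiisopinocampheylborane of the (−)-α-pinene series is made as a reagent and is not counted as a route compound.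

Step 1
Reactants: 1 methyl 3-[(tert-butyldimethylsilyl)oxy]propanoate; 2 methyl 2-[(4-methoxybenzyl)oxy]acetate
Product: 3 racemic α-(silyloxymethyl) β-keto ester
Conditions: LiN(iPr)2 (2.2 equiv), 1 (2.2 equiv), THF, −78 °C; then 2, −78 → −30 °C; AcOH
Reagents that add atoms: none
Why: Crossed Claisen condensation, in which the lithium enolate of 1 (kept cold to suppress β-elimination of silanolate) acylates the activated α-alkoxy ester 2 and the product rests as its stabilised enolate until the quench.

Step 2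
Reactants: 3 racemic β-keto ester
Product: 4 (Z)-enol triflate
Conditions: saturated aqueous LiOH, Tf2O, hexanes, 5 °C
Reagents that add atoms: trifluoromethanesulfonic anhydride, O=S(=O)(OS(=O)(=O)C(F)(F)F)C(F)(F)F
Why: Enol triflation through the lithium-chelated (Z)-enolate of the β-keto ester should place OTf cis to CO2Me, which fixes the tetrasubstituted alkene geometry needed for the later lactone closure.

Step 3
Reactants: 4 (Z)-enol triflate
Product: 5 primary alcohol
Conditions: camphor-10-sulfonic acid (cat.), MeOH, 0 °C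
Reagents that add atoms: none
Why: Acid-catalysed methanolysis removes the primary silyl ether, while the 4-methoxybenzyl ether, the methyl ester and the enol triflate should be inert.

Step 4
Reactants: 5 primary alcohol
Product: 6 acetate (the C7–C8/C11–C13 building block)
Conditions: Ac2O, Et3N, 4-(dimethylamino)pyridine (cat.), CH2Cl2, 0 °C
Reagents that add atoms: acetic anhydride, CC(=O)OC(C)=O
Why: Standard O-acetylation installs the C13 acetate of the target at a stage where the carbon skeleton can no longer enolise, so no elimination of acetate is possible.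

Step 5
Reactants: 7 nerol
Product: 8 (2R,3S)-2,3-epoxynerol
Conditions: Ti(OiPr)4 (cat.), D-(−)-diethyl tartrate (cat.), tBuOOH, 4 Å molecular sieves, CH2Cl2, −20 °C
Reagents that add atoms: tert-butyl hydroperoxide, CC(C)(C)OO
Why: Sharpless asymmetric epoxidation, in which the D-(−)-tartrate titanium complex delivers oxygen to the face of the (Z)-allylic alcohol that gives the (2R,3S)-epoxide (C5 R and C4 S of the target), the isolated trisubstituted alkene being untouched.

Step 6
Reactants: 8 (2R,3S)-2,3-epoxynerol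
Product: 9 cis-epoxy aldehyde
Conditions: Dess–Martin periodinane, NaHCO3, CH2Cl2, 0 °C → rt
Reagents that add atoms: none
Why: Buffered Dess–Martin oxidation should give the cis-epoxy aldehyde without epoxide opening or epimerisation.

Step 7
Reactants: 9 cis-epoxy aldehyde; 6 acetate
Product: 11 butenolide 4-methoxybenzyl ether, via hydroxy ester 10 (not isolated)
Conditions: CrCl2 (4 equiv), NiCl2 (cat.), DMF, rt
Reagents that add atoms: none
Why: Nozaki–Hiyama–Kishi coupling, in which zerovalent nickel inserts into the activated C–OTf bond and the derived alkenylchromium adds to the aldehyde anti to the epoxide C–O bond (Felkin–Anh/Cornforth control by the cis-epoxide), which should set C6 as R, after which the alkoxide lying cis to CO2Me lactonises to the butenolide.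

Step 8
Reactants: 11 butenolide 4-methoxybenzyl ether
Product: 12 C8 primary alcohol
Conditions: DDQ, CH2Cl2/pH 7 buffer, 0 °C
Reagents that add atoms: none
Why: Oxidative cleavage of the 4-methoxybenzyl ether under neutral conditions frees the C8 alcohol and should leave the epoxide, the acetate and the trisubstituted alkene untouched.

Step 9
Reactants: 12 C8 primary alcohol
Product: 13 C8 aldehyde
Conditions: Dess–Martin periodinane, NaHCO3, CH2Cl2, 0 °C
Reagents that add atoms: none
Why: Dess–Martin oxidation of the primary allylic alcohol under non-basic buffered conditions gives the aldehyde and avoids epimerisation at the γ-position C6.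

Step 10
Reactants: 13 C8 aldehyde
Product: 15 (8R)-2-bromoallyl carbinol, via borinate ester 14 (not isolated)
Conditions: allene (excess), B-bromodiisopinocampheylborane [from (−)-α-pinene], CH2Cl2, −78 → 0 °C; then 13, −78 °C; pH 7 buffer, MeOH, H2O2, 0 °C
Reagents that add atoms: allene, C=C=C; B-bromodiisopinocampheylborane, BrB([C@H]1C[C@H]2C[C@@H]([C@@H]1C)C2(C)C)[C@H]1C[C@H]2C[C@@H]([C@@H]1C)C2(C)C
Why: Bromoboration of allene gives the 2-bromoallylborane, and its Brown-type allylboration through a chair transition state is reagent-controlled, the (−)-α-pinene-derived ligands directing attack to the Re face of the aldehyde, which should set C8 as R.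

Step 11
Reactants: 15 (8R)-2-bromoallyl carbinol
Product: 16 C8 methacrylate
Conditions: methacrylic anhydride, Et3N, 4-(dimethylamino)pyridine (cat.), CH2Cl2, 0 °C
Reagents that add atoms: methacrylic anhydride, C=C(C)C(=O)OC(=O)C(C)=C
Why: Nucleophile-catalysed acylation of the secondary alcohol with retention at C8 installs the methacrylate under conditions mild enough for the epoxide and the butenolide.

Step 12
Reactants: 16 C8 methacrylate
Product: 18 seco bromo aldehyde, via ozonide 17 (not isolated)
Conditions: O3, CH2Cl2, −78 °C (Sudan Red 7B end point); then PPh3, −78 °C → rt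
Reagents that add atoms: ozone, [O-][O+]=O
Why: Ozonolysis with reductive work-up, in which the electron-rich trisubstituted alkene reacts far faster than the alkenyl bromide, the methacrylate and the butenolide alkenes, so titration to the indicator end point should unmask the C1 aldehyde selectively.

Step 13
Reactants: 18 seco bromo aldehyde
Product: 19 macrocyclic allylic alcohol (both C1 epimers)
Conditions: CrCl2 (10 equiv), NiCl2 (0.1 equiv), DMSO/THF, 25 °C, slow addition of 18 to high dilution (0.002 M)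
Reagents that add atoms: none
Why: NiCl2 is reduced by CrCl2 to zerovalent nickel, which inserts into the C10–Br bond; transmetalation to trivalent chromium gives an alkenylchromium species that adds to the C1 aldehyde, and the chromium alkoxide is hydrolysed on work-up. The closest known reaction type is the Nozaki–Hiyama–Kishi medium-ring cyclisation of alkenyl halide aldehydes. The ten-membered carbocycle is closed in a 10-exo-trig mode, the aldehyde oxygen ending outside the ring. The only new stereocentre, the C1 carbinol, is not controlled and need not be, because step 14 removes it. The step needs chemoselectivity for the aldehyde over the lactone, the two esters, the epoxide and the two enoate alkenes, which the low basicity and carbonyl selectivity of alkenylchromium reagents secure. It also needs cyclisation to outrun oligomerisation, which high dilution and the turn imposed by the cis-epoxide and the planar C6–C7(=C11)–C8 segment of the butenolide ring should secure.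

Step 14
Reactants: 19 macrocyclic allylic alcohol
Product: 20 CNP0266914.1
Conditions: Dess–Martin periodinane, NaHCO3, CH2Cl2, 0 °C → rt
Reagents that add atoms: none
Why: Dess–Martin oxidation of the allylic alcohol converges both C1 epimers to the cross-conjugated enone and should not affect the epoxide, the esters or the lactone.

**Compound list**

1 | methyl 3-[(tert-butyldimethylsilyl)oxy]propanoate | COC(=O)CCO[Si](C)(C)C(C)(C)C | starting material
2 | methyl 2-[(4-methoxybenzyl)oxy]acetate | COC(=O)COCc1ccc(OC)cc1 | starting material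
3 | methyl 2-{[(tert-butyldimethylsilyl)oxy]methyl}-4-[(4-methoxybenzyl)oxy]-3-oxobutanoate (racemic at C2) | COC(=O)C(CO[Si](C)(C)C(C)(C)C)C(=O)COCc1ccc(OC)cc1 | intermediate
4 | methyl (2Z)-2-{[(tert-butyldimethylsilyl)oxy]methyl}-4-[(4-methoxybenzyl)oxy]-3-{[(trifluoromethyl)sulfonyl]oxy}but-2-enoate | COC(=O)/C(CO[Si](C)(C)C(C)(C)C)=C(\OS(=O)(=O)C(F)(F)F)COCc1ccc(OC)cc1 | intermediate
5 | methyl (2Z)-2-(hydroxymethyl)-4-[(4-methoxybenzyl)oxy]-3-{[(trifluoromethyl)sulfonyl]oxy}but-2-enoate | COC(=O)/C(CO)=C(\OS(=O)(=O)C(F)(F)F)COCc1ccc(OC)cc1 | intermediate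
6 | methyl (2Z)-2-(acetoxymethyl)-4-[(4-methoxybenzyl)oxy]-3-{[(trifluoromethyl)sulfonyl]oxy}but-2-enoate | COC(=O)/C(COC(C)=O)=C(\OS(=O)(=O)C(F)(F)F)COCc1ccc(OC)cc1 | intermediate
7 | nerol, (2Z)-3,7-dimethylocta-2,6-dien-1-ol | CC(C)=CCC/C(C)=C\CO | starting material
8 | [(2R,3S)-3-methyl-3-(4-methylpent-3-en-1-yl)oxiran-2-yl]methanol | CC(C)=CCC[C@]1(C)O[C@@H]1CO | intermediate
9 | (2S,3S)-3-methyl-3-(4-methylpent-3-en-1-yl)oxirane-2-carbaldehyde | CC(C)=CCC[C@]1(C)O[C@@H]1C=O | intermediate
10 | methyl (2Z,4R)-2-(acetoxymethyl)-4-hydroxy-3-{[(4-methoxybenzyl)oxy]methyl}-4-[(2R,3S)-3-methyl-3-(4-methylpent-3-en-1-yl)oxiran-2-yl]but-2-enoate | CC(C)=CCC[C@]1(C)O[C@@H]1[C@H](O)/C(COCc1ccc(OC)cc1)=C(/COC(C)=O)C(=O)OC | intermediate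
11 | {(5R)-4-{[(4-methoxybenzyl)oxy]methyl}-5-[(2R,3S)-3-methyl-3-(4-methylpent-3-en-1-yl)oxiran-2-yl]-2-oxo-2,5-dihydrofuran-3-yl}methyl acetate | CC(C)=CCC[C@]1(C)O[C@@H]1[C@@H]1OC(=O)C(COC(C)=O)=C1COCc1ccc(OC)cc1 | intermediate
12 | {(5R)-4-(hydroxymethyl)-5-[(2R,3S)-3-methyl-3-(4-methylpent-3-en-1-yl)oxiran-2-yl]-2-oxo-2,5-dihydrofuran-3-yl}methyl acetate | CC(C)=CCC[C@]1(C)O[C@@H]1[C@@H]1OC(=O)C(COC(C)=O)=C1CO | intermediate
13 | {(5R)-4-formyl-5-[(2R,3S)-3-methyl-3-(4-methylpent-3-en-1-yl)oxiran-2-yl]-2-oxo-2,5-dihydrofuran-3-yl}methyl acetate | CC(C)=CCC[C@]1(C)O[C@@H]1[C@@H]1OC(=O)C(COC(C)=O)=C1C=O | intermediate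
14 | diisopinocampheylborinate ester of 15 (boron on the C8 oxygen) | CC(C)=CCC[C@]1(C)O[C@@H]1[C@@H]1OC(=O)C(COC(C)=O)=C1[C@H](OB([C@H]2C[C@H]3C[C@@H]([C@@H]2C)C3(C)C)[C@H]2C[C@H]3C[C@@H]([C@@H]2C)C3(C)C)CC(Br)=C | intermediate
15 | {(5R)-4-[(1R)-3-bromo-1-hydroxybut-3-en-1-yl]-5-[(2R,3S)-3-methyl-3-(4-methylpent-3-en-1-yl)oxiran-2-yl]-2-oxo-2,5-dihydrofuran-3-yl}methyl acetate | CC(C)=CCC[C@]1(C)O[C@@H]1[C@@H]1OC(=O)C(COC(C)=O)=C1[C@H](O)CC(Br)=C | intermediate
16 | (1R)-1-{(2R)-4-(acetoxymethyl)-2-[(2R,3S)-3-methyl-3-(4-methylpent-3-en-1-yl)oxiran-2-yl]-5-oxo-2,5-dihydrofuran-3-yl}-3-bromobut-3-en-1-yl 2-methylprop-2-enoate | CC(C)=CCC[C@]1(C)O[C@@H]1[C@@H]1OC(=O)C(COC(C)=O)=C1[C@H](OC(=O)C(C)=C)CC(Br)=C | intermediate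
17 | ozonide (3,3-dimethyl-1,2,4-trioxolane) of the terminal alkene of 16 | CC1(C)OOC(CC[C@]2(C)O[C@@H]2[C@@H]2OC(=O)C(COC(C)=O)=C2[C@H](OC(=O)C(C)=C)CC(Br)=C)O1 | intermediate
18 | (1R)-1-{(2R)-4-(acetoxymethyl)-2-[(2R,3S)-3-methyl-3-(3-oxopropyl)oxiran-2-yl]-5-oxo-2,5-dihydrofuran-3-yl}-3-bromobut-3-en-1-yl 2-methylprop-2-enoate | O=CCC[C@]1(C)O[C@@H]1[C@@H]1OC(=O)C(COC(C)=O)=C1[C@H](OC(=O)C(C)=C)CC(Br)=C | intermediate
19 | (4S,5R,6R,8R)-13-acetoxy-4,5-epoxy-1-hydroxy-8-(methacryloyloxy)germacra-7(11),10(14)-dien-12,6-olide (both C1 epimers) | C=C(C)C(=O)O[C@@H]1CC(=C)C(O)CC[C@]2(C)O[C@@H]2[C@@H]2OC(=O)C(COC(C)=O)=C21 | intermediate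
20 | CNP0266914.1, (4S,5R,6R,8R)-13-acetoxy-4,5-epoxy-8-(methacryloyloxy)-1-oxogermacra-7(11),10(14)-dien-12,6-olide | C=C(C)C(=O)O[C@@H]1CC(=C)C(=O)CC[C@]2(C)O[C@@H]2[C@@H]2OC(=O)C(COC(C)=O)=C21 | target

**Count.** Total: 14 steps. Longest linear sequence: 12 steps (steps 1–4, then 7–14).

**Steps most likely to fail**

1. Step 13 (ring closure). Oxidative addition of zerovalent nickel into the unactivated 1,1-disubstituted alkenyl bromide may be too slow, so that reduction of the aldehyde or intermolecular coupling outruns the closure. Fallback, setting out from 13: the halide is changed to the more reactive iodide. Iodoboration of allene with B-iododiisopinocampheylborane [(−)-α-pinene series] and allylboration of 13 should give {(5R)-4-[(1R)-1-hydroxy-3-iodobut-3-en-1-yl]-5-[(2R,3S)-3-methyl-3-(4-methylpent-3-en-1-yl)oxiran-2-yl]-2-oxo-2,5-dihydrofuran-3-yl}methyl acetate F1. Acylation with methacrylic anhydride gives the methacrylate of this iodo alcohol F2. Ozonolysis with PPh3 work-up gives the seco iodo aldehyde F3, and its closure with CrCl2/NiCl2 at room temperature comes back to the route at 19.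

2. Step 7 (fragment union). The hindered tetrasubstituted enol triflate may transmetalate sluggishly, and facial selectivity at C6 may erode at the temperature the chromium reagent needs. Fallback, setting out from 6 and 9: the triflate is exchanged for iodide [Ni(OAc)2·4H2O (cat.), 1,5-cyclooctadiene, NaI, THF/DMA] to give methyl (2Z)-2-(acetoxymethyl)-3-iodo-4-[(4-methoxybenzyl)oxy]but-2-enoate F4. Iodine–magnesium exchange with iPrMgCl·LiCl at −78 °C and polar Felkin–Anh addition of the alkenylmagnesium to 9 at that temperature give 10, which lactonises and comes back to the route at 11.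

3. Step 10 (C8 stereocentre). Reagent control may be incomplete with this hindered, electron-poor aldehyde, giving poor selectivity at C8. Fallback, setting out from 13: a Barbier allylation (In powder, 2,3-dibromopropene, THF/H2O) gives the C8-epimeric bromo carbinols F5. Dess–Martin oxidation gives the C8 ketone F6. Corey–Bakshi–Shibata reduction with (S)-1-methyl-3,3-diphenyltetrahydro-1H,3H-pyrrolo[1,2-c][1,3,2]oxazaborole and catecholborane at −78 °C, the butenolide carbon acting as the large group, should give the 8R alcohol and come back to the route at 15.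

**Further compounds**

F1 | step 13 | {(5R)-4-[(1R)-1-hydroxy-3-iodobut-3-en-1-yl]-5-[(2R,3S)-3-methyl-3-(4-methylpent-3-en-1-yl)oxiran-2-yl]-2-oxo-2,5-dihydrofuran-3-yl}methyl acetate | CC(C)=CCC[C@]1(C)O[C@@H]1[C@@H]1OC(=O)C(COC(C)=O)=C1[C@H](O)CC(I)=C
F2 | step 13 | (1R)-1-{(2R)-4-(acetoxymethyl)-2-[(2R,3S)-3-methyl-3-(4-methylpent-3-en-1-yl)oxiran-2-yl]-5-oxo-2,5-dihydrofuran-3-yl}-3-iodobut-3-en-1-yl 2-methylprop-2-enoate | CC(C)=CCC[C@]1(C)O[C@@H]1[C@@H]1OC(=O)C(COC(C)=O)=C1[C@H](OC(=O)C(C)=C)CC(I)=C
F3 | step 13 | (1R)-1-{(2R)-4-(acetoxymethyl)-2-[(2R,3S)-3-methyl-3-(3-oxopropyl)oxiran-2-yl]-5-oxo-2,5-dihydrofuran-3-yl}-3-iodobut-3-en-1-yl 2-methylprop-2-enoate | O=CCC[C@]1(C)O[C@@H]1[C@@H]1OC(=O)C(COC(C)=O)=C1[C@H](OC(=O)C(C)=C)CC(I)=C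
F4 | step 7 | methyl (2Z)-2-(acetoxymethyl)-3-iodo-4-[(4-methoxybenzyl)oxy]but-2-enoate | COC(=O)/C(COC(C)=O)=C(\I)COCc1ccc(OC)cc1
F5 | step 10 | {(5R)-4-(3-bromo-1-hydroxybut-3-en-1-yl)-5-[(2R,3S)-3-methyl-3-(4-methylpent-3-en-1-yl)oxiran-2-yl]-2-oxo-2,5-dihydrofuran-3-yl}methyl acetate (both C8 epimers) | CC(C)=CCC[C@]1(C)O[C@@H]1[C@@H]1OC(=O)C(COC(C)=O)=C1C(O)CC(Br)=C
F6 | step 10 | {(5R)-4-(3-bromobut-3-enoyl)-5-[(2R,3S)-3-methyl-3-(4-methylpent-3-en-1-yl)oxiran-2-yl]-2-oxo-2,5-dihydrofuran-3-yl}methyl acetate | CC(C)=CCC[C@]1(C)O[C@@H]1[C@@H]1OC(=O)C(COC(C)=O)=C1C(=O)CC(Br)=C
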